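Turn every constant into a rate at the charged amounts before asking who wins in these two flasks.

    starting material + reagent → target (k1 = 1.2 L mol⁻¹ s⁻¹)
    second substrate + reagent → second product (k2 = 0.80 L mol⁻¹ s⁻¹)
    starting material + second substrate → cross product (k3 = 0.42 L mol⁻¹ s⁻¹)
    2 starting material → homo dimer (k4 = 2.2 L mol⁻¹ s⁻¹)
    second substrate ⇌ dormant form (K5 = 0.38, k5 = 0.0041 s⁻¹)

all flasks: starting material 11 mM; reagent 33.0 mM; time 10 min
- cedar: second substrate 72.0 mM
- maple: second substrate 55.0 mM

- a species is counted by the starting material in it: one homo dimer counts as two
- a doubled species enters its step squared and goes two at a time
- run time (cedar): 10 min

- which of the two there is more of at the end, cedar (cross product / target)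
- which of the two there is more of at the end, maple (cross product / target)
- amount of target at the end, in percent of the starting material charged, cedar
- amount of target at the end, in percent of the starting material charged, maple

At the bench we would use a rule of thumb. Starting material meets reagent and second substrate side by side, so target over cross product should equal the ratio of the two rates at the charge, a selectivity factor. That gives 1.71 in maple and 1.31 in cedar, and target wins both.

But the rule needs the reagent to stand still. In maple, reagent is lost at 3.43 min⁻¹ and starting material at 6.67 min⁻¹, so the reagent falls half as fast. In cedar the two rates are 4.25 min⁻¹ and 7.09 min⁻¹, a ratio of 0.599. Neither ratio is small, so the rule has passed its border.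

If both losses ran exponentially, starting material would meet, on average over its life, a reagent level reduced by its own loss rate over the sum of both. Applying that factor gives 1.13 for maple and 0.819 for cedar. This discounted ratio, the charged ratio times the loss rate of starting material over the sum of both loss rates, puts cedar below one. We commit to cross product ahead in cedar and target ahead in maple. Homo dimer enters this ratio through the loss rate of starting material, but the ratio sets target against cross product, so our reckoning stops short of percentages.

The forecast calls cross product for cedar and target for maple, with target at 32% (28% to 36%) and 37% (33% to 42%), reasoning that the “reagent is rapidly depleted by the large excess of second substrate”. Its calls match ours; its percentages are its own.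

After 10 min the flasks hold 30.6% target in cedar and 36.5% in maple. Cross product stands at 38.7% in cedar and 30.6% in maple, so target over cross product reads 0.791 and 1.19, beside our discounted 0.819 and 1.13. For the neighbour of maple charged with 94 mM of second substrate, the discounted ratio is 0.592. That flask ends with target at 25.2% and cross product at 46.8%, a ratio of 0.538.

All constants are invented; the result is computed.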